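The route rests on cutting ring A (C1–C5, C10) across C4–C5 and C2–C3. Its C1=C10 alkene at the ring fusion, flanked by the quaternary C4 (CH3, carboxyl) and the C5 methine, is the signature of a Diels–Alder adduct of a 1-vinylcyclohexene and a methacrylate. One exo-selective, Lewis-acid-promoted cycloaddition of methyl methacrylate onto a ring-B diene (C5=C10–C1=C2) therefore closes ring A, forms two C–C bonds and sets C4 and C5, with the alkene delivered in place. The diene, (5R,6S)-6-allyl-5,6-dimethyl-1-vinylcyclohexene, already carries C8 and C9 and comes in three steps from 2-methylcyclohex-2-enone. The allyl group is later grown into the propionylated side chain.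

Key step: step 4

Remarks on the chemistry:
- Halimane locants are used in the text. In the octahydronaphthalene names C1 = halimane C4, C8a = C5, C6 = C8 and C5 = C9, so the target is 4S,5S,8R,9S.
- Assumption: the phosphoramidite antipode in step 1 is the one that gives the 3R enolate; if the sense of induction on this 2-substituted enone is opposite, the mirror-image ligand is taken.

Step 1
Reactants: 1 2-methylcyclohex-2-en-1-one; 2 allyl bromide
Product: 5 (2S,3R)-2-allyl-2,3-dimethylcyclohexan-1-one, via dimethylaluminium enolate 3 (not isolated), via lithium aluminate enolate 4 (not isolated)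
Conditions: Cu(OTf)2 (2 mol%), (R,S,S)-binaphthol-derived bis(1-phenylethyl)amine phosphoramidite (4 mol%), AlMe3, Et2O, −30 °C; then MeLi, THF/DMPU, −30 to 0 °C; then 2, 0 °C to rt
Reagents that add atoms: trimethylaluminium, C[Al](C)C
Why: Copper-catalysed asymmetric conjugate addition of AlMe3 sets C3 (later C8) as R under ligand control, and the aluminium enolate, activated as its lithium aluminate, is C-allylated anti to the neighbouring C3 methyl group, which sets the quaternary C2 (later C9) as S with the two methyl groups cis (tandem conjugate addition–enolate alkylation).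

Step 2
Reactants: 5 (2S,3R)-2-allyl-2,3-dimethylcyclohexan-1-one
Product: 7 (5R,6S)-6-allyl-5,6-dimethylcyclohex-1-en-1-yl trifluoromethanesulfonate, via lithium enolate 6 (not isolated)
Conditions: LiN(iPr)2, THF, −78 °C; then PhNTf2, −78 °C to rt; aq. NH4Cl
Reagents that add atoms: N-phenylbis(trifluoromethanesulfonimide), O=S(=O)(N(c1ccccc1)S(=O)(=O)C(F)(F)F)C(F)(F)F
Why: Only C6 carries α-hydrogens, so deprotonation gives a single enolate that is O-sulfonylated (enol triflate formation) without touching either stereocenter.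

Step 3
Reactants: 7 (5R,6S)-6-allyl-5,6-dimethylcyclohex-1-en-1-yl trifluoromethanesulfonate; 8 tributyl(vinyl)stannane
Product: 9 (5R,6S)-6-allyl-5,6-dimethyl-1-vinylcyclohex-1-ene
Conditions: Pd(PPh3)4 (5 mol%), LiCl (3 equiv), THF, 65 °C
Reagents that add atoms: none
Why: Stille coupling of an enol triflate with a vinylstannane under zerovalent palladium and LiCl is a standard entry to 1-vinylcyclohexenes and leaves the allyl group and both stereocenters unchanged.

Step 4
Reactants: 9 (5R,6S)-6-allyl-5,6-dimethyl-1-vinylcyclohex-1-ene; 10 methyl methacrylate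
Product: 11 methyl (1S,5S,6R,8aS)-5-allyl-1,5,6-trimethyl-1,2,3,5,6,7,8,8a-octahydronaphthalene-1-carboxylate
Conditions: 10 (5 equiv), EtAlCl2 (0.5 equiv), 2,6-di-tert-butyl-4-methylpyridine (0.1 equiv), CH2Cl2, −40 to 0 °C
Reagents that add atoms: none
Why: EtAlCl2-bound methyl methacrylate adds to the s-cis diene C5=C10–C1=C2 in a concerted, asynchronous [4+2] cycloaddition (the s-cis form is favoured because the s-trans form would push C2 into the quaternary C9), the closest known reaction type being the Lewis-acid-promoted Diels–Alder reaction of 1-vinylcyclohexenes with α-alkylacrylates. Ring A (C1–C5, C10) closes by this intermolecular, suprafacial 4+2 annulation onto ring B, bond C2–C3 leading and bond C4–C5 following, with C1=C10 arising directly at the ring fusion. Regiochemistry follows from the β-CH2 of the acrylate bonding to the unsubstituted terminus C2 (largest HOMO coefficient, least hindered, developing positive charge shared by tertiary C10 and secondary C5), so the carbonyl-bearing carbon C4 meets C5. C4 is set relative to C5 by ester-exo (methyl-endo) topicity, expected because the aluminium-complexed ester avoids the fully substituted C9 beside the internal diene carbon C10; this places the ester cis to H5 and gives 4S. C5 is set by the diene face: in the reactive half-chair the C9 allyl group is pseudoaxial, anti to the axial C8 methyl, and the C9 methyl lies near the diene plane, so the dienophile should add to the face opposite the allyl group, giving 5S with C4 cis to the C9 methyl. The step thus needs ortho regiochemistry, exo topicity and anti-allyl facial attack at once; the first two rest on the diene substitution pattern, the third on the C8/C9 centres and is the least secure.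

Step 5
Reactants: 11 methyl (1S,5S,6R,8aS)-5-allyl-1,5,6-trimethyl-1,2,3,5,6,7,8,8a-octahydronaphthalene-1-carboxylate
Product: 13 methyl (1S,5S,6R,8aS)-5-(3-hydroxypropyl)-1,5,6-trimethyl-1,2,3,5,6,7,8,8a-octahydronaphthalene-1-carboxylate, via B-alkyl-9-BBN adduct 12 (not isolated)
Conditions: 9-BBN, THF, 0 °C to rt; then NaOH, H2O2, 0 °C
Reagents that add atoms: hydrogen peroxide, OO
Why: Hydroboration–oxidation with 9-BBN engages only the monosubstituted allyl alkene, boron going to the terminal carbon, while the hindered trisubstituted C1=C10 alkene and the neopentyl-type ester stay intact; no stereocenter is formed.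

Step 6
Reactants: 13 methyl (1S,5S,6R,8aS)-5-(3-hydroxypropyl)-1,5,6-trimethyl-1,2,3,5,6,7,8,8a-octahydronaphthalene-1-carboxylate
Product: 14 methyl (1S,5S,6R,8aS)-1,5,6-trimethyl-5-(3-oxopropyl)-1,2,3,5,6,7,8,8a-octahydronaphthalene-1-carboxylate
Conditions: Dess–Martin periodinane, CH2Cl2, rt
Reagents that add atoms: none
Why: Dess–Martin oxidation takes a primary alcohol to the aldehyde and stops there under near-neutral conditions that should not move the C1=C10 alkene.

Step 7
Reactants: 14 methyl (1S,5S,6R,8aS)-1,5,6-trimethyl-5-(3-oxopropyl)-1,2,3,5,6,7,8,8a-octahydronaphthalene-1-carboxylate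
Product: 15 methyl (1S,5S,6R,8aS)-5-(but-3-yn-1-yl)-1,5,6-trimethyl-1,2,3,5,6,7,8,8a-octahydronaphthalene-1-carboxylate
Conditions: dimethyl (1-diazo-2-oxopropyl)phosphonate, K2CO3, MeOH, 0 °C to rt
Reagents that add atoms: dimethyl (1-diazo-2-oxopropyl)phosphonate, COP(=O)(OC)C(=[N+]=[N-])C(C)=O
Why: Seyferth–Gilbert homologation in its Ohira–Bestmann form turns the aldehyde into the terminal alkyne with one added carbon under mild K2CO3/MeOH, in which the methyl ester can at most exchange with itself.

Step 8
Reactants: 15 methyl (1S,5S,6R,8aS)-5-(but-3-yn-1-yl)-1,5,6-trimethyl-1,2,3,5,6,7,8,8a-octahydronaphthalene-1-carboxylate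
Product: 17 methyl (1S,5S,6R,8aS)-5-[(3E)-5-hydroxy-3-methylpent-3-en-1-yl]-1,5,6-trimethyl-1,2,3,5,6,7,8,8a-octahydronaphthalene-1-carboxylate, via alkenyldimethylalane 16 (not isolated)
Conditions: AlMe3 (3 equiv), Cp2ZrCl2 (0.25 equiv), CH2Cl2, 0 °C to rt; then (CH2O)n, THF, 0 °C to rt; aq. NH4Cl
Reagents that add atoms: trimethylaluminium, C[Al](C)C; paraformaldehyde (as formaldehyde), C=O
Why: Negishi zirconium-catalysed methylalumination adds CH3 and Al syn across the terminal alkyne with methyl on the internal carbon, and the alkenylalane is hydroxymethylated by formaldehyde with retention, which fixes the 13E geometry; the hindered C4 ester has no α-hydrogen and should only complex AlMe3 at room temperature.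

Step 9
Reactants: 17 methyl (1S,5S,6R,8aS)-5-[(3E)-5-hydroxy-3-methylpent-3-en-1-yl]-1,5,6-trimethyl-1,2,3,5,6,7,8,8a-octahydronaphthalene-1-carboxylate
Product: 18 (1S,5S,6R,8aS)-5-[(3E)-5-hydroxy-3-methylpent-3-en-1-yl]-1,5,6-trimethyl-1,2,3,5,6,7,8,8a-octahydronaphthalene-1-carboxylic acid
Conditions: NaSEt (6 equiv), DMF, 90 °C; then aq. HCl
Reagents that add atoms: none
Why: Thiolate cleaves the ester by SN2 attack at the O-methyl carbon instead of the shielded carbonyl, the usual way to free hindered quaternary methyl esters, and leaves the alcohol (as alkoxide), both alkenes and all stereocenters unchanged.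

Step 10
Reactants: 18 (1S,5S,6R,8aS)-5-[(3E)-5-hydroxy-3-methylpent-3-en-1-yl]-1,5,6-trimethyl-1,2,3,5,6,7,8,8a-octahydronaphthalene-1-carboxylic acid
Product: 19 (1S,5S,6R,8aS)-1,5,6-trimethyl-5-[(3E)-3-methyl-5-(propanoyloxy)pent-3-en-1-yl]-1,2,3,5,6,7,8,8a-octahydronaphthalene-1-carboxylic acid
Conditions: (EtCO)2O (1.5 equiv), pyridine, DMAP (cat.), CH2Cl2, 0 °C to rt; then H2O/THF, NaHCO3; acidify
Reagents that add atoms: propionic anhydride, CCC(=O)OC(=O)CC
Why: DMAP-catalysed O-acylation esterifies the primary allylic alcohol, and any mixed anhydride formed at the hindered C4 acid is hydrolysed at its propionyl carbonyl during the aqueous bicarbonate stir, returning the free acid.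

Compound list
1 | 2-methylcyclohex-2-en-1-one | CC1=CCCCC1=O | starting material
2 | allyl bromide | C=CCBr | starting material
3 | dimethyl{[(3R)-2,3-dimethylcyclohex-1-en-1-yl]oxy}alane (dimethylaluminium enolate) | CC1=C(O[Al](C)C)CCC[C@H]1C | intermediate
4 | lithium trimethyl{[(3R)-2,3-dimethylcyclohex-1-en-1-yl]oxy}aluminate | [Li+].CC1=C(O[Al-](C)(C)C)CCC[C@H]1C | intermediate
5 | (2S,3R)-2-allyl-2,3-dimethylcyclohexan-1-one | C=CC[C@]1(C)C(=O)CCC[C@H]1C | intermediate
6 | lithium (5R,6S)-6-allyl-5,6-dimethylcyclohex-1-en-1-olate | C=CC[C@]1(C)C(O[Li])=CCC[C@H]1C | intermediate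
7 | (5R,6S)-6-allyl-5,6-dimethylcyclohex-1-en-1-yl trifluoromethanesulfonate | C=CC[C@]1(C)C(OS(=O)(=O)C(F)(F)F)=CCC[C@H]1C | intermediate
8 | tributyl(vinyl)stannane | C=C[Sn](CCCC)(CCCC)CCCC | starting material
9 | (5R,6S)-6-allyl-5,6-dimethyl-1-vinylcyclohex-1-ene | C=CC[C@]1(C)C(C=C)=CCC[C@H]1C | intermediate
10 | methyl methacrylate | C=C(C)C(=O)OC | starting material
11 | methyl (1S,5S,6R,8aS)-5-allyl-1,5,6-trimethyl-1,2,3,5,6,7,8,8a-octahydronaphthalene-1-carboxylate | C=CC[C@]1(C)C2=CCC[C@](C)(C(=O)OC)[C@H]2CC[C@H]1C | intermediate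
12 | methyl (1S,5S,6R,8aS)-5-[3-(9-borabicyclo[3.3.1]nonan-9-yl)propyl]-1,5,6-trimethyl-1,2,3,5,6,7,8,8a-octahydronaphthalene-1-carboxylate | C1CCC2CCCC1B2CCC[C@]1(C)C2=CCC[C@](C)(C(=O)OC)[C@H]2CC[C@H]1C | intermediate
13 | methyl (1S,5S,6R,8aS)-5-(3-hydroxypropyl)-1,5,6-trimethyl-1,2,3,5,6,7,8,8a-octahydronaphthalene-1-carboxylate | OCCC[C@]1(C)C2=CCC[C@](C)(C(=O)OC)[C@H]2CC[C@H]1C | intermediate
14 | methyl (1S,5S,6R,8aS)-1,5,6-trimethyl-5-(3-oxopropyl)-1,2,3,5,6,7,8,8a-octahydronaphthalene-1-carboxylate | O=CCC[C@]1(C)C2=CCC[C@](C)(C(=O)OC)[C@H]2CC[C@H]1C | intermediate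
15 | methyl (1S,5S,6R,8aS)-5-(but-3-yn-1-yl)-1,5,6-trimethyl-1,2,3,5,6,7,8,8a-octahydronaphthalene-1-carboxylate | C#CCC[C@]1(C)C2=CCC[C@](C)(C(=O)OC)[C@H]2CC[C@H]1C | intermediate
16 | methyl (1S,5S,6R,8aS)-5-[(3E)-4-(dimethylalumanyl)-3-methylbut-3-en-1-yl]-1,5,6-trimethyl-1,2,3,5,6,7,8,8a-octahydronaphthalene-1-carboxylate | C[Al](C)/C=C(\C)CC[C@]1(C)C2=CCC[C@](C)(C(=O)OC)[C@H]2CC[C@H]1C | intermediate
17 | methyl (1S,5S,6R,8aS)-5-[(3E)-5-hydroxy-3-methylpent-3-en-1-yl]-1,5,6-trimethyl-1,2,3,5,6,7,8,8a-octahydronaphthalene-1-carboxylate | OC/C=C(\C)CC[C@]1(C)C2=CCC[C@](C)(C(=O)OC)[C@H]2CC[C@H]1C | intermediate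
18 | (1S,5S,6R,8aS)-5-[(3E)-5-hydroxy-3-methylpent-3-en-1-yl]-1,5,6-trimethyl-1,2,3,5,6,7,8,8a-octahydronaphthalene-1-carboxylic acid | OC/C=C(\C)CC[C@]1(C)C2=CCC[C@](C)(C(=O)O)[C@H]2CC[C@H]1C | intermediate
19 | (1S,5S,6R,8aS)-1,5,6-trimethyl-5-[(3E)-3-methyl-5-(propanoyloxy)pent-3-en-1-yl]-1,2,3,5,6,7,8,8a-octahydronaphthalene-1-carboxylic acid | CCC(=O)OC/C=C(\C)CC[C@]1(C)C2=CCC[C@](C)(C(=O)O)[C@H]2CC[C@H]1C | target

Total step count: 10. Longest linear sequence: 10 steps (1 to 19).

Steps most likely to fail

Step 4. The diene may be attacked on both faces, because half-chairs with the C9 methyl or the C9 allyl pseudoaxial are both accessible. Some endo-ester addition may erode the C4/C5 relationship, and the Lewis acid may trigger diene oligomerisation or migration of C1=C10. The fallback moves from substrate control to catalyst control with a more reactive dienophile. Setting out from 9, methacrolein is added at −78 °C in CH2Cl2 with a chiral oxazaborolidinium triflimide (diphenylprolinol-derived B-aryl oxazaborolidine activated by Tf2NH). The catalyst enantiomer is chosen so that its control of the dienophile face, combined with the reliable formyl-exo mode of α-methylacrolein, forces addition to the required diene face. This should give (1S,5S,6R,8aS)-5-allyl-1,5,6-trimethyl-1,2,3,5,6,7,8,8a-octahydronaphthalene-1-carbaldehyde F1. Pinnick oxidation (NaClO2, NaH2PO4, 2-methyl-2-butene, t-BuOH/H2O) would give (1S,5S,6R,8aS)-5-allyl-1,5,6-trimethyl-1,2,3,5,6,7,8,8a-octahydronaphthalene-1-carboxylic acid F2. Methylation with MeI/K2CO3 in DMF comes back to the route at 11.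

Step 8. Methylaluminium species may attack the C4 ester during the long carboalumination, or the alkenylalane may be protonated instead of captured by formaldehyde, giving the 2-methylalkene. The fallback avoids the alkyne and aluminium altogether and builds the trisubstituted alkene by olefination. Setting out from 14, MeMgBr in THF at −78 °C adds to the aldehyde only, giving methyl (1S,5S,6R,8aS)-5-(3-hydroxybutyl)-1,5,6-trimethyl-1,2,3,5,6,7,8,8a-octahydronaphthalene-1-carboxylate F3 as a mixture of carbinol epimers. Dess–Martin oxidation gives the methyl ketone methyl (1S,5S,6R,8aS)-1,5,6-trimethyl-5-(3-oxobutyl)-1,2,3,5,6,7,8,8a-octahydronaphthalene-1-carboxylate F4. Horner–Wadsworth–Emmons reaction with triethyl phosphonoacetate/NaH in THF should give mainly methyl (1S,5S,6R,8aS)-5-[(3E)-5-ethoxy-3-methyl-5-oxopent-3-en-1-yl]-1,5,6-trimethyl-1,2,3,5,6,7,8,8a-octahydronaphthalene-1-carboxylate F5, the minor Z isomer being removed by chromatography. DIBAL-H at −78 °C reduces the unhindered conjugated ethyl ester in preference to the shielded C4 ester and comes back to the route at 17.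

Step 1. Alkylation of the aluminate enolate may be sluggish or give O- and poly-allylation, and the one-pot format hides the enantiomeric purity of the conjugate addition. The fallback separates the two events through an isolated, regiodefined enol ether. Setting out from 1, the same copper-catalysed AlMe3 addition is quenched with TMSOTf to give trimethyl{[(3R)-2,3-dimethylcyclohex-1-en-1-yl]oxy}silane F6, which is purified and its enantiomeric purity checked. MeLi in THF at 0 °C then releases the lithium enolate, lithium (3R)-2,3-dimethylcyclohex-1-en-1-olate F7, and allylation with 2 in THF/DMPU at −78 to 0 °C comes back to the route at 5.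

Further compounds
F1 | step 4 | (1S,5S,6R,8aS)-5-allyl-1,5,6-trimethyl-1,2,3,5,6,7,8,8a-octahydronaphthalene-1-carbaldehyde | C=CC[C@]1(C)C2=CCC[C@](C)(C=O)[C@H]2CC[C@H]1C
F2 | step 4 | (1S,5S,6R,8aS)-5-allyl-1,5,6-trimethyl-1,2,3,5,6,7,8,8a-octahydronaphthalene-1-carboxylic acid | C=CC[C@]1(C)C2=CCC[C@](C)(C(=O)O)[C@H]2CC[C@H]1C
F3 | step 8 | methyl (1S,5S,6R,8aS)-5-(3-hydroxybutyl)-1,5,6-trimethyl-1,2,3,5,6,7,8,8a-octahydronaphthalene-1-carboxylate (both carbinol epimers) | CC(O)CC[C@]1(C)C2=CCC[C@](C)(C(=O)OC)[C@H]2CC[C@H]1C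
F4 | step 8 | methyl (1S,5S,6R,8aS)-1,5,6-trimethyl-5-(3-oxobutyl)-1,2,3,5,6,7,8,8a-octahydronaphthalene-1-carboxylate | CC(=O)CC[C@]1(C)C2=CCC[C@](C)(C(=O)OC)[C@H]2CC[C@H]1C
F5 | step 8 | methyl (1S,5S,6R,8aS)-5-[(3E)-5-ethoxy-3-methyl-5-oxopent-3-en-1-yl]-1,5,6-trimethyl-1,2,3,5,6,7,8,8a-octahydronaphthalene-1-carboxylate | CCOC(=O)/C=C(\C)CC[C@]1(C)C2=CCC[C@](C)(C(=O)OC)[C@H]2CC[C@H]1C
F6 | step 1 | trimethyl{[(3R)-2,3-dimethylcyclohex-1-en-1-yl]oxy}silane | CC1=C(O[Si](C)(C)C)CCC[C@H]1C
F7 | step 1 | lithium (3R)-2,3-dimethylcyclohex-1-en-1-olate | CC1=C(O[Li])CCC[C@H]1C
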